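All runs were generated by integration with constants of no real substance; the scatter is artificial.

**Straight line.** The dusk flask loses 0.0700 min⁻¹ of its charge of L per minute over its first 2.00 min and 0.0700 min⁻¹ over its last 2.00 min. So you are looking at a steady stream, not a decay.

| setting | dusk | flask |
|---|---|---|
| L | 0.075 M | 0.050 M |
| D | 3 equiv | 3.00 equiv |
| remark | run made earlier |  |
| time |  | 30 min |

dusk run (percent of the L charged)

| time / min | Z / % | L / % |
|---|---|---|
| 2.00 | 11 | 86 |
| 4.00 | 21 | 74 |
| 5.00 | 26 | 67 |
| 8.00 | 40 | 49 |
| 10.0 | 45 | 35 |

(scatter of a reading: 1.5 percentage points)

- at the start none of L is in solution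
- a reading or a percentage of Z counts all its forms, free or not

- time up to 30 min at which Z stands highest
- the amount of Z, in percent of the L charged, at that time
- earliest time at which at least nineteen twentieths of that best amount are there, in min
- latest time at which they still are, in min

**Counting turnovers.** By its last reading, dusk has passed 65 percentage points of a charge in 10.0 min, so one whole charge takes 15.4 min. Suppose the stream carries the same amount per minute whatever the charge. The new flask holds 0.667 of the dusk charge, so it needs 10.3 min. That is the turnover time, the time in which the stream carries one whole charge of L away. With 3.00 equiv of D, L is the limiting reagent, so I expect Z to peak near this time.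

**First doubt.** A stream proportional to D would keep the fraction per minute unchanged between the flasks, and the time would stay at 15.4 min. But in dusk such a stream, with D down to 0.783 of its charge by what L has taken, and lower still if D has another way out, takes 11 points or less in the last interval. The readings show 14 points, each with a scatter of 1.5 points. That weakens the doubt without removing it, and I keep 10.3 min.

**Second doubt.** Z trails the L lost by 20 points at that dusk reading. If Z is lost at a steady fraction per minute, the gap grows with the square of the turnovers and, at one turnover, in proportion to the turnover time. That gives a peak of 68.4%. Part of the gap may be material still on its way, so I take this as a low estimate.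

**The forecast.** It says 13.5 min, 64%, and a window from 11.5 min to 16.5 min, later and lower than my figures, on the ground that “Solids would then run out at 10–15 min”.

**The flask.** It gives 11.9 min, 76.3%, and a window from 11.0 min to 14.5 min.

    L ⇌ Q, rate k1*(cs1 - [Q]) while solid is left; crystals form when [Q] > cs1 (solubility = 3.80 mM, k = 0.0215 s⁻¹)
    Q + D → Z (k = 1.72 L mol⁻¹ s⁻¹)
    Z ⇌ G (K = 3.03, k = 9.96 × 10⁻⁴ s⁻¹)
    D → X (k = 0.00106 s⁻¹)
    E ⇌ Z, rate k5*(cs5 - [Z]) while solid is left; crystals form when [Z] > cs5 (solubility = 17.0 mM, k = 0.128 s⁻¹)
    L + Z → J (k = 0.00658 L mol⁻¹ s⁻¹)

**Smaller charge.** In this flask the peak comes at 1.16 turnover times, with L at 0%, and Z stands 7.9 points above my low estimate. The neighbouring flask, charged with 0.030 M of L at the same equivalents, has a turnover time of 6.15 min. The same count puts its peak at 81.1%, and it reaches 79.3%. Its 30 min are 4.88 turnover times against 2.91 in the flask, and by then the neighbouring flask holds 35.1% of Z and 62.6% of G.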